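**Plan**

1. Retrosynthesis: the O1–C2 bond of the dihydropyran ring (ring B) is cut first, giving a phenol and a 1,1-disubstituted alkene. Then C3–C4 is cut (aryl aldehyde plus 2-methylallyl nucleophile), then C4–C4a (formylation) and the C8–acyl bond (Friedel–Crafts acylation) on the benzene ring (ring A).
2. Forward: ring A is fully substituted first (acyl group, silyl ether, formyl group). The C2/C3 unit with both future C2 methyl carbons is joined at C4 by asymmetric 2-methylallylboration, and ring B is closed last through O1–C2.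
3. Enabling feature: C2 is a fully substituted, stereochemically silent ether carbon with two methyl groups, 1,3 to the C4 carbinol and at six-ring distance from the oxygen on C8a. It can therefore be the internal carbon of a 2-methylallyl alkene, with one methyl made by hydrogen-atom delivery to the alkene CH2 under non-acidic cobalt hydride catalysis that the acid-labile benzylic carbinol should tolerate.
4. Choice of ring oxygen: the C8 ketone chelates its two flanking hydroxyls (on C7 and C8a). The only non-chelated hydroxyl (on C5, para to the ketone) is silylated in step 2 and stays blocked, so at ring closure C8a–OH is the only free ortho oxygen.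
5. Stereochemistry: the single stereocentre C4 (R) is set by reagent control in the Brown 2-methylallylboration (isopinocampheyl groups from (−)-α-pinene, Re face of the aldehyde). It is kept by avoiding acid in every later step.

Key step: step 7

Assumption: read from the SMILES, the carbinol carbon is (4R); atoms are numbered as in the chroman product throughout (O1, C2, C3, C4, C4a, C5 to C8, C8a), and 2-methylphloroglucinol is taken as commercially available.

**Route**

Step 1
Reactants: 1 2-methylbenzene-1,3,5-triol; 2 3-phenylpropanoyl chloride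
Product: 3 1-(2,4,6-trihydroxy-3-methylphenyl)-3-phenylpropan-1-one
Conditions: AlCl3 (3 equiv), PhNO2/CH2Cl2, 0 °C to rt; then ice/1 M HCl
Reagents that add atoms: none
Why: Friedel–Crafts C-acylation of the electron-rich triol, whose two free ring positions are equivalent, should give one monoketone, the first acyl group slowing a second acylation.

Step 2
Reactants: 3 1-(2,4,6-trihydroxy-3-methylphenyl)-3-phenylpropan-1-one
Product: 4 1-{2,6-dihydroxy-3-methyl-4-[(triisopropylsilyl)oxy]phenyl}-3-phenylpropan-1-one
Conditions: iPr3SiCl (1.05 equiv), imidazole (2 equiv), DMF, 0 °C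
Reagents that add atoms: triisopropylsilyl chloride, CC(C)[Si](Cl)(C(C)C)C(C)C
Why: Regioselective O-silylation is expected at the hydroxyl para to the ketone, the most acidic and the only one not held in a hydrogen-bonded chelate, while the bulky silyl chloride avoids the two ortho hydroxyls.

Step 3
Reactants: 4 1-{2,6-dihydroxy-3-methyl-4-[(triisopropylsilyl)oxy]phenyl}-3-phenylpropan-1-one
Product: 6 2,4-dihydroxy-5-methyl-3-(3-phenylpropanoyl)-6-[(triisopropylsilyl)oxy]benzaldehyde, via chloro methyl ether 5 (not isolated)
Conditions: Cl2CHOMe (1.3 equiv), TiCl4 (2.5 equiv), CH2Cl2, −78 to −20 °C; then ice-water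
Reagents that add atoms: dichloromethyl methyl ether, COC(Cl)Cl; water, O
Why: Rieche formylation should place the one-carbon unit on the only remaining ring C–H, ortho to the titanium phenoxide, and water converts the chloro methyl ether into the aldehyde.

Step 4
Reactants: 6 2,4-dihydroxy-5-methyl-3-(3-phenylpropanoyl)-6-[(triisopropylsilyl)oxy]benzaldehyde
Product: 7 2,4-bis(allyloxy)-5-methyl-3-(3-phenylpropanoyl)-6-[(triisopropylsilyl)oxy]benzaldehyde
Conditions: allyl bromide (3 equiv), K2CO3 (3 equiv), DMF, rt
Reagents that add atoms: allyl bromide, C=CCBr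
Why: Williamson O-allylation caps the two acidic chelated phenols, which would otherwise quench the allylborane and deactivate the aldehyde, with a group removable later under neutral conditions.

Step 5
Reactants: 7 2,4-bis(allyloxy)-5-methyl-3-(3-phenylpropanoyl)-6-[(triisopropylsilyl)oxy]benzaldehyde
Product: 9 1-{2,6-bis(allyloxy)-3-[(1R)-1-hydroxy-3-methylbut-3-en-1-yl]-5-methyl-4-[(triisopropylsilyl)oxy]phenyl}-3-phenylpropan-1-one, via borinate ester 8 (not isolated)
Conditions: (+)-Ipc2BOMe [from (−)-α-pinene] (1.5 equiv), 2-methylallylmagnesium chloride (1.4 equiv), Et2O, 0 °C to rt; then 7, −78 °C; then NaBO3·4H2O, THF/H2O, rt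
Reagents that add atoms: 2-methylallylmagnesium chloride, CC(=C)C[Mg]Cl (its 2-methylallyl group ends in 9); (+)-B-methoxydiisopinocampheylborane, COB([C@H]1C[C@H]2C[C@@H]([C@@H]1C)C2(C)C)[C@H]1C[C@H]2C[C@@H]([C@@H]1C)C2(C)C (boron and isopinocampheyl groups are carried only in 8)
Why: Brown allylboration through a chair Zimmerman–Traxler transition state should add the 2-methylallyl group to the Re face of the aldehyde under control of the isopinocampheyl groups from (−)-α-pinene, giving the (R)-carbinol, while the hindered ketone does not react at −78 °C.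

Step 6
Reactants: 9 1-{2,6-bis(allyloxy)-3-[(1R)-1-hydroxy-3-methylbut-3-en-1-yl]-5-methyl-4-[(triisopropylsilyl)oxy]phenyl}-3-phenylpropan-1-one
Product: 10 1-{2,6-dihydroxy-3-[(1R)-1-hydroxy-3-methylbut-3-en-1-yl]-5-methyl-4-[(triisopropylsilyl)oxy]phenyl}-3-phenylpropan-1-one
Conditions: Pd(PPh3)4 (5 mol %), morpholine (10 equiv), THF, rt; pH 6 phosphate buffer work-up
Reagents that add atoms: none
Why: Tsuji–Trost-type deallylation by zerovalent palladium, with morpholine trapping the π-allyl unit, should free both phenols without acid, leaving the silyl ether, the carbinol and the 1,1-disubstituted alkene untouched.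

Step 7
Reactants: 10 1-{2,6-dihydroxy-3-[(1R)-1-hydroxy-3-methylbut-3-en-1-yl]-5-methyl-4-[(triisopropylsilyl)oxy]phenyl}-3-phenylpropan-1-one
Product: 11 1-{(4R)-4,7-dihydroxy-2,2,6-trimethyl-5-[(triisopropylsilyl)oxy]-3,4-dihydro-2H-chromen-8-yl}-3-phenylpropan-1-one
Conditions: [N,N'-bis(3,5-di-tert-butylsalicylidene)-1,2-cyclohexanediaminato]cobalt, C36H52CoN2O2 (divalent cobalt, racemic ligand, 5 mol %), N-fluoro-2,4,6-trimethylpyridinium tetrafluoroborate (1.5 equiv), (Me2SiH)2O (1.5 equiv), PhCF3, 0 °C to rt, argon
Reagents that add atoms: none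
Why: The cobalt salen complex is oxidised by the N-fluoropyridinium salt and turned by the silane into a cobalt hydride, which transfers a hydrogen atom to the terminal CH2 of the 1,1-disubstituted alkene; the tertiary radical passes by radical–polar crossover to a cation-like alkylcobalt centre that the C8a hydroxyl displaces to form the O1–C2 bond, the released proton being held by 2,4,6-trimethylpyridine. The closest known reaction type is the cobalt-salen-catalysed, Mukaiyama-type intramolecular hydroalkoxylation of unactivated alkenes by alcohols and phenols to cyclic ethers. Ring B closes in the 6-exo mode with respect to the alkene, whose CH2 terminus becomes the second methyl group on C2. No stereocentre is created, C2 being gem-dimethyl, and C4 should keep the R configuration from step 5 because nothing more acidic than a pyridinium salt is present to ionise the benzylic carbinol. The step needs Markovnikov regioselectivity, secured by the stability of the tertiary radical, and attack by the C8a oxygen alone, secured by the silyl ether on the C5 oxygen, by the para position of the C7 hydroxyl and by the strain of the oxetane that the C4 hydroxyl would have to close.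

Step 8
Reactants: 11 1-{(4R)-4,7-dihydroxy-2,2,6-trimethyl-5-[(triisopropylsilyl)oxy]-3,4-dihydro-2H-chromen-8-yl}-3-phenylpropan-1-one
Product: 12 1-[(4R)-4,5,7-trihydroxy-2,2,6-trimethyl-3,4-dihydro-2H-chromen-8-yl]-3-phenylpropan-1-one
Conditions: Bu4NF/AcOH (1:1, 1.5 equiv), THF, 0 °C; pH 6 buffer work-up, Et3N-deactivated silica
Reagents that add atoms: none
Why: Fluoride-induced cleavage of the aryl silyl ether, buffered with acetic acid, should release the C5 hydroxyl without acid or strong base that could ionise or eliminate the C4 carbinol.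

**Compound list**

1 | 2-methylbenzene-1,3,5-triol (2-methylphloroglucinol) | Cc1c(O)cc(O)cc1O | starting material
2 | 3-phenylpropanoyl chloride | O=C(Cl)CCc1ccccc1 | starting material
3 | 1-(2,4,6-trihydroxy-3-methylphenyl)-3-phenylpropan-1-one | Cc1c(O)cc(O)c(C(=O)CCc2ccccc2)c1O | intermediate
4 | 1-{2,6-dihydroxy-3-methyl-4-[(triisopropylsilyl)oxy]phenyl}-3-phenylpropan-1-one | Cc1c(O[Si](C(C)C)(C(C)C)C(C)C)cc(O)c(C(=O)CCc2ccccc2)c1O | intermediate
5 | 1-{3-[chloro(methoxy)methyl]-2,6-dihydroxy-5-methyl-4-[(triisopropylsilyl)oxy]phenyl}-3-phenylpropan-1-one (racemic at the chloro ether carbon, formed in the flask) | Cc1c(O[Si](C(C)C)(C(C)C)C(C)C)c(C(Cl)OC)c(O)c(C(=O)CCc2ccccc2)c1O | intermediate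
6 | 2,4-dihydroxy-5-methyl-3-(3-phenylpropanoyl)-6-[(triisopropylsilyl)oxy]benzaldehyde | Cc1c(O[Si](C(C)C)(C(C)C)C(C)C)c(C=O)c(O)c(C(=O)CCc2ccccc2)c1O | intermediate
7 | 2,4-bis(allyloxy)-5-methyl-3-(3-phenylpropanoyl)-6-[(triisopropylsilyl)oxy]benzaldehyde | Cc1c(O[Si](C(C)C)(C(C)C)C(C)C)c(C=O)c(OCC=C)c(C(=O)CCc2ccccc2)c1OCC=C | intermediate
8 | (1R)-1-{2,4-bis(allyloxy)-5-methyl-3-(3-phenylpropanoyl)-6-[(triisopropylsilyl)oxy]phenyl}-3-methylbut-3-en-1-yl diisopinocampheylborinate (isopinocampheyl groups from (−)-α-pinene, formed in the flask) | Cc1c(O[Si](C(C)C)(C(C)C)C(C)C)c([C@H](OB([C@H]2C[C@H]3C[C@@H]([C@@H]2C)C3(C)C)[C@H]2C[C@H]3C[C@@H]([C@@H]2C)C3(C)C)CC(C)=C)c(OCC=C)c(C(=O)CCc2ccccc2)c1OCC=C | intermediate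
9 | 1-{2,6-bis(allyloxy)-3-[(1R)-1-hydroxy-3-methylbut-3-en-1-yl]-5-methyl-4-[(triisopropylsilyl)oxy]phenyl}-3-phenylpropan-1-one | Cc1c(O[Si](C(C)C)(C(C)C)C(C)C)c([C@H](O)CC(C)=C)c(OCC=C)c(C(=O)CCc2ccccc2)c1OCC=C | intermediate
10 | 1-{2,6-dihydroxy-3-[(1R)-1-hydroxy-3-methylbut-3-en-1-yl]-5-methyl-4-[(triisopropylsilyl)oxy]phenyl}-3-phenylpropan-1-one | Cc1c(O[Si](C(C)C)(C(C)C)C(C)C)c([C@H](O)CC(C)=C)c(O)c(C(=O)CCc2ccccc2)c1O | intermediate
11 | 1-{(4R)-4,7-dihydroxy-2,2,6-trimethyl-5-[(triisopropylsilyl)oxy]-3,4-dihydro-2H-chromen-8-yl}-3-phenylpropan-1-one | Cc1c(O)c(C(=O)CCc2ccccc2)c2c(c1O[Si](C(C)C)(C(C)C)C(C)C)[C@H](O)CC(C)(C)O2 | intermediate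
12 | 1-[(4R)-4,5,7-trihydroxy-2,2,6-trimethyl-3,4-dihydro-2H-chromen-8-yl]-3-phenylpropan-1-one | Cc1c(O)c(C(=O)CCc2ccccc2)c2c(c1O)[C@H](O)CC(C)(C)O2 | target

**Step count and risks**

Total step count: 8. Longest linear sequence: 8 steps (1 to 12).

Steps most likely to fail:

- **Step 7.** Capture of the tertiary centre by fluoride, or loss of a proton from it, may outrun attack by the ketone-chelated phenol. The β-hydroxy cation-like centre may fragment in a retro-Prins sense, the N–F oxidant may fluorinate ring A, or the hydroxyaryl ketone may bind cobalt and stall turnover. Fallback, from 10 back to 11: intramolecular alkoxymercuration with Hg(OCOCH3)2 (divalent mercury) in THF over NaHCO3 should add the C8a oxygen to the internal alkene carbon under two-electron Markovnikov control. This gives {[(4R)-4,7-dihydroxy-2,6-dimethyl-8-(3-phenylpropanoyl)-5-[(triisopropylsilyl)oxy]-3,4-dihydro-2H-chromen-2-yl]methyl}mercury acetate F1 as both C2 epimers. Alkaline NaBH4 at 0 °C then replaces mercury by hydrogen, and both epimers converge on 11.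

- **Step 3.** Chelation-assisted loss of the silyl group under TiCl4 and HCl may occur once the formyl group sits beside it, or the electrophile may attack the ketone α-carbon. Fallback, from 4 back to 6: magnesium-mediated ortho-formylation (MgCl2, Et3N, paraformaldehyde, MeCN, reflux) works under basic conditions through the magnesium phenoxide of the hydroxyl next to the free ring position. Hydroxymethylation there gives 1-{2,6-dihydroxy-3-(hydroxymethyl)-5-methyl-4-[(triisopropylsilyl)oxy]phenyl}-3-phenylpropan-1-one F2, which a further equivalent of formaldehyde oxidises in the flask by hydride transfer to 6.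

- **Step 5.** Facial discrimination may be poor and addition slow on the aldehyde crowded by two ortho oxygen substituents, with erosion of enantiomeric purity. Fallback, from 7 back to 9: catalyst-controlled allylboration with 2-methylallylboronic acid pinacol ester (1.5 equiv) and (R)-3,3'-bis(2,4,6-triisopropylphenyl)-1,1'-binaphthyl-2,2'-diyl hydrogen phosphate (5 mol %) in toluene at −30 °C. Here the chiral Brønsted acid organises the chair transition state and is expected to deliver the Re-face adduct. The product is 2-{(1R)-1-[2,4-bis(allyloxy)-5-methyl-3-(3-phenylpropanoyl)-6-[(triisopropylsilyl)oxy]phenyl]-3-methylbut-3-en-1-yloxy}-4,4,5,5-tetramethyl-1,3,2-dioxaborolane F3, hydrolysed on work-up to 9. The sense of induction would be checked on 9 through its Mosher esters, and the enantiomeric acid used if needed.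

**Further compounds**

F1 | step 7 | {[(4R)-4,7-dihydroxy-2,6-dimethyl-8-(3-phenylpropanoyl)-5-[(triisopropylsilyl)oxy]-3,4-dihydro-2H-chromen-2-yl]methyl}mercury acetate (both C2 epimers) | Cc1c(O)c(C(=O)CCc2ccccc2)c2c(c1O[Si](C(C)C)(C(C)C)C(C)C)[C@H](O)CC(C)(C[Hg]OC(C)=O)O2
F2 | step 3 | 1-{2,6-dihydroxy-3-(hydroxymethyl)-5-methyl-4-[(triisopropylsilyl)oxy]phenyl}-3-phenylpropan-1-one | Cc1c(O[Si](C(C)C)(C(C)C)C(C)C)c(CO)c(O)c(C(=O)CCc2ccccc2)c1O
F3 | step 5 | 2-{(1R)-1-[2,4-bis(allyloxy)-5-methyl-3-(3-phenylpropanoyl)-6-[(triisopropylsilyl)oxy]phenyl]-3-methylbut-3-en-1-yloxy}-4,4,5,5-tetramethyl-1,3,2-dioxaborolane | Cc1c(O[Si](C(C)C)(C(C)C)C(C)C)c([C@H](OB2OC(C)(C)C(C)(C)O2)CC(C)=C)c(OCC=C)c(C(=O)CCc2ccccc2)c1OCC=C
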